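**Plan**

- Labels: C1 methyl-bearing bridgehead, C2 enol carbon, C3 acylated carbon, C4 ring A ketone, C5 second bridgehead, C6 CH2, C7 CH carrying the hydroxyisopropyl group, C8 CMe2, C9 ring-fusion CH, C10 CH2, C11 bridging ketone; ring A = C1-C2-C3-C4-C5-C11, ring B = C1-C10-C9-C5-C11, ring C = C5-C6-C7-C8-C9.
- Enabling feature: rings B and C are a cis-fused diquinane in which C11 (ketone) and C7 (ketone level until the side chain is made) stand 1,4 through C5-C6; a C11-methoxy cyclopropyl ketone from an oxa-di-pi-methane rearrangement releases exactly this pattern.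
- Cuts, in retrosynthetic order: C3–acyl; C2–C3 (Claisen) and C4–C5 (bridgehead aldol), which removes ring A; the C7 side chain back to a C7 ketone; the C6–C11 cyclopropane bond; C6–C7 and C5–C11 (photochemical 1,2-acyl shift); C1–C11 and C9–C10 (Diels–Alder); one C8 methyl (dearomatising methylation).
- Forward: cyclohexadienone, bicyclo[2.2.2]octenone, rings B and C together in the photochemical step, cyclopropane opening, side chain at C7, ring A by acetylation of C5 and Claisen closure, acyl group last.
- Stereochemistry: C1 and C9 from the endo Diels–Alder adduct, resolved at that stage; C5 from the enforced cis ring fusion; C7 from convex-face hydrogenation; the acyl stereocentre from (R)-2-methylbutanoic acid.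

Key step: step 4

Assumption: the enantiomers of adduct 6 are taken to be separable on a polysaccharide chiral phase, and the absolute configuration of the collected enantiomer is to be confirmed by anomalous-dispersion X-ray analysis before it is carried on.
Remark: in 6 and 7 the bicyclo[2.2.2]octene locants map onto the target labels as C1 to C11, C2 to C1, C3 to C10, C4 to C9, with C5 to C8 unchanged; from 8 onward the target labels are used. "Convex" is the face of the cis-diquinane that carries C9–H and C5–H; "concave" is the inner face.
Remark: the enolised trione of ring A is drawn as the C2 enol throughout; its tautomers interconvert.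

**Step 1**
Reactants: 1 2-methoxy-6-methylphenol; 2 iodomethane
Product: 4 2-methoxy-6,6-dimethylcyclohexa-2,4-dien-1-one, via sodium phenoxide 3 (not isolated)
Conditions: NaH, toluene, 0 °C to rt; then 2 (5 equiv), 60 °C, sealed vessel; product used at once
Reagents that add atoms: none
Why: Alkylative dearomatisation of a 2,6-disubstituted phenoxide, in which the tightly aggregated sodium salt in a non-polar solvent is expected to be methylated at the methyl-bearing ortho carbon (attack there keeps the methoxy group conjugated as an enol ether) and the new quaternary carbon blocks rearomatisation.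

**Step 2**
Reactants: 4 2-methoxy-6,6-dimethylcyclohexa-2,4-dien-1-one; 5 methyl methacrylate
Product: 6 racemic methyl 1-methoxy-2,8,8-trimethyl-7-oxobicyclo[2.2.2]oct-5-ene-2-carboxylate (ester endo)
Conditions: neat 5 (10 equiv), BHT (1 mol %), 90 °C, sealed tube
Reagents that add atoms: none
Why: Thermal Diels–Alder reaction of a cyclohexa-2,4-dienone, in which the methoxy-bearing diene terminus joins the ester-bearing carbon of the dienophile (ortho rule) and the ester takes the endo position, syn to the new alkene and away from the ketone bridge, which fixes the relative configuration of the future C1 and C9.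

**Step 3**
Reactants: 6 racemic Diels–Alder adduct
Product: 7 methyl (1S,2R,4R)-1-methoxy-2,8,8-trimethyl-7-oxobicyclo[2.2.2]oct-5-ene-2-carboxylate
Conditions: preparative supercritical-fluid chromatography, amylose tris(3,5-dimethylphenylcarbamate) stationary phase, CO2/MeOH
Reagents that add atoms: none
Why: Resolution of the racemate by chromatography on a chiral stationary phase, placed early so that only the enantiomer whose C2 and C4 become C1 and C9 of the target enters the photochemical step.

**Step 4**
Reactants: 7 bridgehead-methoxy bicyclo[2.2.2]octenone ester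
Product: 8 methoxycyclopropane-fused diquinane keto ester
Conditions: hν (300 nm, Pyrex), acetone (solvent and triplet sensitiser), 0.01 M, argon-purged, rt
Reagents that add atoms: none
Why: Oxa-di-pi-methane rearrangement: triplet energy transfer from acetone excites the beta,gamma-unsaturated ketone, the carbonyl carbon C7 bonds to the near alkene carbon C6, the bond from C7 to the methoxy bridgehead C11 breaks, and the C11 radical recombines with the far alkene carbon C5. The closest known reaction is the sensitised rearrangement of bicyclo[2.2.2]oct-5-en-2-ones, bridgehead-alkoxy ones included, to tricyclo[3.3.0.0(2,8)]octan-3-ones. Ring C closes by the 1,2-acyl shift (3-exo attack of C6 on the carbonyl carbon, then opening of the oxycyclopropane toward C11), and ring B closes by 3-exo radical recombination between C11 and C5, which also makes the temporary C5-C6-C11 cyclopropane. The lasting new stereocentre C5 is controlled by the bicyclic frame, since C11 can reach only the alkene face to which it is already tethered, so the C5/C9 fusion must be cis; the C6 centre is lost again in step 5. The step needs the triplet 1,2-shift to win over the singlet 1,3-acyl shift and over alpha-cleavage with loss of CO, which is secured by the rigid enone geometry of the substrate (C=O and C=C held in overlap, a single alkene) together with light absorption by the sensitiser only; the ester, endo in 7, ends on the convex face next to C11, where ring A is closed later.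

**Step 5**
Reactants: 8 methoxycyclopropane-fused diquinane keto ester
Product: 9 C7-keto C11-dimethyl ketal diquinane ester
Conditions: camphorsulfonic acid (10 mol %), dry MeOH, 0 °C to rt; Et3N quench
Reagents that add atoms: methanol CO
Why: Acid-catalysed opening of a donor–acceptor cyclopropane (a 2-alkoxycyclopropyl ketone), in which the protonated C7 ketone pulls and the methoxy group pushes so that only the C6–C11 bond breaks, and methanol captures the C11 oxocarbenium ion as the dimethyl ketal, unveiling the 1,4-dicarbonyl pattern with its two carbonyls already differentiated.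

**Step 6**
Reactants: 9 C7-keto C11-dimethyl ketal diquinane ester
Product: 11 C6=C7 enol triflate, via potassium enolate 10 (not isolated)
Conditions: KN(SiMe3)2, THF, −78 °C; then PhNTf2, −78 to 0 °C; H2O work-up
Reagents that add atoms: N-phenylbis(trifluoromethanesulfonimide) O=S(=O)(N(c1ccccc1)S(=O)(=O)C(F)(F)F)C(F)(F)F
Why: Enol triflate formation from a ketone enolate, regiochemically unambiguous because C6 is the only enolisable position (C11 is a ketal, C8 and C1 are quaternary).

**Step 7**
Reactants: 11 C6=C7 enol triflate; 12 carbon monoxide; 13 tetramethylstannane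
Product: 14 C7-acetyl C6=C7 enone
Conditions: Pd(PPh3)4 (5 mol %), LiCl (3 equiv), 12 (3 bar), 13 (1.5 equiv), DMF, 60 °C
Reagents that add atoms: none
Why: Carbonylative Stille coupling, in which oxidative addition of the alkenyl triflate to zerovalent palladium, CO insertion and methyl transfer from tin give the methyl enone without touching the ester or the ketal.

**Step 8**
Reactants: 14 C7-acetyl C6=C7 enone
Product: 15 saturated C7-acetyl ketal ester (acetyl on the concave face)
Conditions: H2 (1 bar), Pd/C (10 wt %), EtOAc, rt
Reagents that add atoms: none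
Why: Heterogeneous hydrogenation of the enone C=C from the convex face of the cis-diquinane (the concave face is shielded by ring B, the C11 methoxy groups and the C1 methyl), which places H on C7 on the convex side and the acetyl group on the concave side as the target requires.

**Step 9**
Reactants: 15 saturated C7-acetyl ketal ester; 16 methyllithium
Product: 17 C7-(2-hydroxypropan-2-yl) ketal ester
Conditions: 16 added to anhydrous CeCl3, THF, −78 °C; then 15, −78 °C; aq. NH4Cl
Reagents that add atoms: none
Why: Organocerium 1,2-addition to a methyl ketone, chosen because the weakly basic reagent adds faster than it enolises, so C7 is not epimerised and the hindered C1 ester and the ketal are left alone.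

**Step 10**
Reactants: 17 C7-(2-hydroxypropan-2-yl) ketal ester
Product: 18 triethylsilyl ether of 17
Conditions: Et3SiOTf, 2,6-lutidine, CH2Cl2, −78 °C
Reagents that add atoms: triethylsilyl trifluoromethanesulfonate CC[Si](CC)(CC)OS(=O)(=O)C(F)(F)F
Why: Silylation of a tertiary alcohol by a silyl triflate, needed because a free alkoxide held on the concave face next to C11 could later add to that ketone and open the 1,3-dicarbonyl array by retro-Claisen cleavage.

**Step 11**
Reactants: 18 triethylsilyl ether ketal ester
Product: 19 C11 ketone (diquinane keto ester, silyl ether)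
Conditions: pyridinium p-toluenesulfonate (20 mol %), acetone/H2O 9:1, 40 °C
Reagents that add atoms: water O
Why: Mild acid-catalysed hydrolysis of a dimethyl ketal, which is expected to proceed under conditions that leave the tertiary triethylsilyl ether and the methyl ester intact.

**Step 12**
Reactants: 19 C11 ketone; 20 acetaldehyde
Product: 22 C5-(1-hydroxyethyl) aldol (carbinol epimers), via lithium enolate 21 (not isolated)
Conditions: LiN(iPr)2, THF, −78 °C; then 20 (3 equiv), −78 °C; AcOH quench at −78 °C
Reagents that add atoms: none
Why: Directed aldol addition, in which C5–H is the only alpha-hydrogen of the C11 ketone and the enolate is attacked on the convex face, the only one that keeps the diquinane cis-fused, so the new C4–C5 bond is cis to C9–H and to the C1 ester; the carbinol centre forms as a mixture and is removed in step 13.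

**Step 13**
Reactants: 22 C5-(1-hydroxyethyl) aldol
Product: 23 C5-acetyl diketo ester
Conditions: Dess–Martin periodinane, CH2Cl2, 0 °C to rt
Reagents that add atoms: none
Why: Dess–Martin oxidation of a secondary alcohol to the methyl ketone under near-neutral conditions that avoid retro-aldol cleavage, both carbinol epimers converging on one product.

**Step 14**
Reactants: 23 C5-acetyl diketo ester
Product: 24 tricyclic enolised trione lacking the C3 acyl group (silyl ether)
Conditions: LiN(SiMe3)2 (3 equiv), THF, −78 to 0 °C; AcOH quench
Reagents that add atoms: none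
Why: Intramolecular Claisen (Dieckmann-type) condensation, in which the acetyl methyl group is the only acidic C–H position, its enolate attacks the cis-disposed C1 ester through a six-membered transition state to form C2–C3 and close ring A, and deprotonation of the resulting beta-diketone drives the equilibrium.

**Step 15**
Reactants: 24 tricyclic enolised trione; 25 (R)-2-methylbutanoic acid
Product: 27 triethylsilyl ether of the target, via enol ester 26 (not isolated)
Conditions: DCC, DMAP (30 mol %), CH2Cl2, 0 °C to rt
Reagents that add atoms: none
Why: Carbodiimide-mediated O-acylation of the enolised 1,3-dione followed by DMAP-promoted O-to-C acyl migration, the usual route to 2-acylcycloalkane-1,3-diones, with the chelated C-acyl trione as the thermodynamic sink and the acid alpha-stereocentre expected to survive because no strong base is present.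

**Step 16**
Reactants: 27 triethylsilyl ether of the target
Product: 28 CNP0207052.1
Conditions: HF·pyridine, THF, 0 °C to rt
Reagents that add atoms: none
Why: Fluoride-mediated cleavage of a tertiary silyl ether under buffered acidic conditions that the enolised triketone should tolerate.

**Compound list**

1 | 2-methoxy-6-methylphenol | COc1cccc(C)c1O | starting material
2 | iodomethane | CI | starting material
3 | sodium 2-methoxy-6-methylphenoxide | COc1cccc(C)c1[O-].[Na+] | intermediate (not isolated)
4 | 2-methoxy-6,6-dimethylcyclohexa-2,4-dien-1-one | COC1=CC=CC(C)(C)C1=O | intermediate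
5 | methyl methacrylate | C=C(C)C(=O)OC | starting material
6 | racemic methyl 1-methoxy-2,8,8-trimethyl-7-oxobicyclo[2.2.2]oct-5-ene-2-carboxylate, ester endo (syn to C5=C6); both enantiomers written | COC(=O)[C@]1(C)C[C@H]2C(C)(C)C(=O)[C@]1(OC)C=C2.COC(=O)[C@@]1(C)C[C@@H]2C(C)(C)C(=O)[C@@]1(OC)C=C2 | intermediate
7 | methyl (1S,2R,4R)-1-methoxy-2,8,8-trimethyl-7-oxobicyclo[2.2.2]oct-5-ene-2-carboxylate | COC(=O)[C@]1(C)C[C@H]2C(C)(C)C(=O)[C@]1(OC)C=C2 | intermediate (key-step precursor)
8 | methoxycyclopropane-fused diquinane keto ester: C5-C6-C11 cyclopropane with OMe on C11, C7 ketone, C8 Me2, C1 with Me (syn to ring C) and CO2Me (anti to ring C) | COC(=O)[C@]1(C)C[C@H]2C(C)(C)C(=O)[C@@H]3[C@H]2[C@]13OC | intermediate (key-step product)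
9 | C7-keto C11-dimethyl ketal diquinane ester: cis-fused (C5–H, C9–H convex), C1 CO2Me convex and Me concave, C8 Me2 | COC(=O)[C@]1(C)C[C@H]2C(C)(C)C(=O)C[C@H]2C1(OC)OC | intermediate
10 | potassium enolate of 9 (C6=C7–OK) | COC(=O)[C@]1(C)C[C@H]2C(C)(C)C([O-])=C[C@H]2C1(OC)OC.[K+] | intermediate (not isolated)
11 | C6=C7 enol triflate of 9 | COC(=O)[C@]1(C)C[C@H]2C(C)(C)C(OS(=O)(=O)C(F)(F)F)=C[C@H]2C1(OC)OC | intermediate
12 | carbon monoxide | [C-]#[O+] | starting material
13 | tetramethylstannane | C[Sn](C)(C)C | starting material
14 | C7-acetyl C6=C7 enone (ketal ester) | COC(=O)[C@]1(C)C[C@H]2C(C)(C)C(C(C)=O)=C[C@H]2C1(OC)OC | intermediate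
15 | saturated C7-acetyl ketal ester, acetyl on the concave face (cis to C11), C7–H convex | COC(=O)[C@]1(C)C[C@H]2C(C)(C)[C@@H](C(C)=O)C[C@H]2C1(OC)OC | intermediate
16 | methyllithium | [Li]C | starting material
17 | C7-(2-hydroxypropan-2-yl) ketal ester | COC(=O)[C@]1(C)C[C@H]2C(C)(C)[C@@H](C(C)(C)O)C[C@H]2C1(OC)OC | intermediate
18 | triethylsilyl ether of 17 | COC(=O)[C@]1(C)C[C@H]2C(C)(C)[C@@H](C(C)(C)O[Si](CC)(CC)CC)C[C@H]2C1(OC)OC | intermediate
19 | C11 ketone: cis-diquinane keto ester with C7 silyloxyisopropyl group (concave) | COC(=O)[C@]1(C)C[C@H]2C(C)(C)[C@@H](C(C)(C)O[Si](CC)(CC)CC)C[C@H]2C1=O | intermediate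
20 | acetaldehyde | CC=O | starting material
21 | lithium enolate of 19 (C5=C11–OLi) | COC(=O)[C@]1(C)C[C@H]2C(C)(C)[C@@H](C(C)(C)O[Si](CC)(CC)CC)CC2=C1[O-].[Li+] | intermediate (not isolated)
22 | C5-(1-hydroxyethyl) aldol, new C4–C5 bond on the convex face, carbinol epimers | COC(=O)[C@]1(C)C[C@H]2C(C)(C)[C@@H](C(C)(C)O[Si](CC)(CC)CC)C[C@@]2(C(C)O)C1=O | intermediate
23 | C5-acetyl diketo ester | COC(=O)[C@]1(C)C[C@H]2C(C)(C)[C@@H](C(C)(C)O[Si](CC)(CC)CC)C[C@@]2(C(C)=O)C1=O | intermediate
24 | tricyclic enolised trione (rings A, B, C) without the C3 acyl group, silyl ether | C1=C(O)[C@]2(C)C[C@H]3C(C)(C)[C@@H](C(C)(C)O[Si](CC)(CC)CC)C[C@@]3(C1=O)C2=O | intermediate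
25 | (R)-2-methylbutanoic acid | CC[C@@H](C)C(=O)O | starting material
26 | enol ester: O-(R)-2-methylbutanoyl derivative of 24 at the C2 oxygen | C1=C(OC(=O)[C@H](C)CC)[C@]2(C)C[C@H]3C(C)(C)[C@@H](C(C)(C)O[Si](CC)(CC)CC)C[C@@]3(C1=O)C2=O | intermediate (not isolated)
27 | triethylsilyl ether of the target (C3 acylated) | CC[C@@H](C)C(=O)C1=C(O)[C@]2(C)C[C@H]3C(C)(C)[C@@H](C(C)(C)O[Si](CC)(CC)CC)C[C@@]3(C1=O)C2=O | intermediate
28 | CNP0207052.1 | CC[C@@H](C)C(=O)C1=C(O)[C@]2(C)C[C@H]3C(C)(C)[C@@H](C(C)(C)O)C[C@@]3(C1=O)C2=O | target

**Step count and risks**

Total step count: 16. Longest linear sequence: 16 steps (1 to 28).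

Steps most likely to fail:

1. Step 1. Methylation at oxygen, at the methoxy-bearing ortho carbon or at the para carbon, and Diels–Alder dimerisation of the dienone may outrun the wanted C-methylation. Fallback: oxidative instead of alkylative dearomatisation, so that the position of the sp3 carbon is fixed by the substrate. It sets out from methyl methacrylate 5 (phenol 1 is replaced by commercial 2-hydroxy-3-methoxybenzyl alcohol F1) and returns at racemic adduct 6. Adler–Becker oxidation of F1 (NaIO4, aqueous MeCN, 0 °C) in the presence of excess 5 should give 5-methoxy-1-oxaspiro[2.5]octa-5,7-dien-4-one F2, trapped in situ as the endo Diels–Alder adduct, spiroepoxy ketone F3. Zn/NH4Cl in aqueous MeOH should open the alpha-keto epoxide to hydroxymethyl ketone F4. CrO3/H2SO4 in acetone should oxidise it to beta-keto acid F5, which loses CO2 to give ketone F6. NaH and excess iodomethane 2 in THF should then methylate the only enolisable carbon twice, through monomethyl ketone F7, to give 6.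

2. Step 12. Reversal of the aldol addition at the congested C5 and attack of the lithium aldolate on the neighbouring C1 ester (lactone formation) may erode the product. Fallback: a Mukaiyama aldol addition, in which no free alkoxide is present. It sets out from ketone 19 and returns at aldol 22. Me3SiOTf and Et3N in CH2Cl2 at 0 °C should give trimethylsilyl enol ether F8, and acetaldehyde 20 with BF3·OEt2 in CH2Cl2 at −78 °C should add on the convex face to give 22 after aqueous work-up.

3. Step 15. The O-to-C acyl migration may stall at the enol ester on the hindered bicyclic dione, and the acyl alpha-carbon may epimerise through a ketene or an acylpyridinium enolate. Fallback: acylation of a C3 carbanion instead of acyl migration. It sets out from trione 24 and returns at 27. Me3SiCHN2 in MeOH/toluene should give methyl enol ether F9 (either regioisomer serves; the C2 ether is drawn). Lithium 2,2,6,6-tetramethylpiperidide in THF at −78 °C should remove the vinylic C3 hydrogen to give C3-lithio species F10, which is trapped with (R)-2-methylbutanoyl chloride F11 (from acid 25, (COCl)2, cat. DMF, CH2Cl2) to give C3-acyl enol ether F12. LiCl in DMSO at 100 °C should then cleave the O-methyl group to give 27.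

**Further compounds**

F1 | step 1 | 2-hydroxy-3-methoxybenzyl alcohol (commercial) | COc1cccc(CO)c1O
F2 | step 1 | 5-methoxy-1-oxaspiro[2.5]octa-5,7-dien-4-one | COC1=CC=CC2(CO2)C1=O
F3 | step 1 | racemic spiroepoxide analogue of 6 (oxirane spiro carbon in place of CMe2; ring configuration drawn as in 7, spiro carbon either way) | COC(=O)[C@]1(C)C[C@H]2C3(CO3)C(=O)[C@]1(OC)C=C2
F4 | step 1 | racemic hydroxymethyl ketone (CH(CH2OH) in place of CMe2) | COC(=O)[C@]1(C)C[C@H]2C(CO)C(=O)[C@]1(OC)C=C2
F5 | step 1 | racemic beta-keto acid (CH(CO2H) in place of CMe2) | COC(=O)[C@]1(C)C[C@H]2C(C(=O)O)C(=O)[C@]1(OC)C=C2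
F6 | step 1 | racemic methyl 1-methoxy-2-methyl-7-oxobicyclo[2.2.2]oct-5-ene-2-carboxylate (CH2 in place of CMe2) | COC(=O)[C@]1(C)C[C@H]2CC(=O)[C@]1(OC)C=C2
F7 | step 1 | racemic monomethyl ketone (CHMe in place of CMe2) | COC(=O)[C@]1(C)C[C@H]2C(C)C(=O)[C@]1(OC)C=C2
F8 | step 12 | trimethylsilyl enol ether of 19 (C5=C11–OSiMe3) | COC(=O)[C@]1(C)C[C@H]2C(C)(C)[C@@H](C(C)(C)O[Si](CC)(CC)CC)CC2=C1O[Si](C)(C)C
F9 | step 15 | methyl enol ether of 24 (C2–OMe) | C1=C(OC)[C@]2(C)C[C@H]3C(C)(C)[C@@H](C(C)(C)O[Si](CC)(CC)CC)C[C@@]3(C1=O)C2=O
F10 | step 15 | C3-lithio derivative of F9 | [Li]C1=C(OC)[C@]2(C)C[C@H]3C(C)(C)[C@@H](C(C)(C)O[Si](CC)(CC)CC)C[C@@]3(C1=O)C2=O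
F11 | step 15 | (R)-2-methylbutanoyl chloride | CC[C@@H](C)C(=O)Cl
F12 | step 15 | C3-acyl methyl enol ether | CC[C@@H](C)C(=O)C1=C(OC)[C@]2(C)C[C@H]3C(C)(C)[C@@H](C(C)(C)O[Si](CC)(CC)CC)C[C@@]3(C1=O)C2=O
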